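**Plan**
- The retrosynthesis first turns the five phenols of the target into benzyl ethers (13), then cuts the C6–CH3 and C8–CH3 bonds of ring A to give the 6,8-diiodide 10 and trimethylboroxine.
- The cut is possible because C6 and C8 are the only unsubstituted carbons of ring A, and each lies ortho or para to all three oxygen-bearing carbons (C5, C7, C8a). They are the most nucleophilic carbons of the flavone, so they accept iodine selectively and iodine is then exchanged for methyl.
- The C–I bonds go back to C–H, the 3-O–CH3 bond to a free 3-hydroxyl, and that hydroxyl to the rhamnoside of myricitrin, which masks O3 while the other phenols are benzylated.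
- In the forward direction no ring is built: rings A, B and C come intact from myricitrin. The order is benzylation, deglycosylation, 3-O-methylation, diiodination, 5-O-benzylation, twofold methyl coupling, hydrogenolysis.
- The target has no stereocentre; the rhamnose stereocentres leave with the sugar in step 2.

Key step: step 6

Assumption: the 5-hydroxyl, hydrogen-bonded to the C4 carbonyl, is taken to stay free under carbonate-mediated benzylation and methylation near room temperature, as is usual for 5-hydroxyflavones, and is therefore etherified separately in step 5.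

Step 1
Reactants: 1 myricitrin; 2 benzyl bromide
Product: 3 tetrabenzylmyricitrin (7,3',4',5'-tetra-O-benzylmyricetin 3-O-α-L-rhamnopyranoside)
Conditions: BnBr (4.4 equiv), K2CO3 (5 equiv), degassed DMF, 45 °C, Ar
Reagents that add atoms: benzyl bromide 2, BrCc1ccccc1
Why: Williamson ether synthesis: carbonate deprotonates only the four acidic phenols at C7, C3', C4' and C5', while the chelated 5-hydroxyl and the rhamnose alcohols should stay free and the glycoside keeps O3 blocked.

Step 2
Reactants: 3 tetrabenzylmyricitrin
Product: 4 tetrabenzylmyricetin (7,3',4',5'-tetrabenzyloxy-3,5-dihydroxyflavone)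
Conditions: 3 M aq. HCl, 1,4-dioxane, 90 °C
Reagents that add atoms: none
Why: Acid-catalysed glycoside hydrolysis through the rhamnosyl oxocarbenium ion should release the 3-hydroxyl, the aryl benzyl ethers being stable to aqueous HCl.

Step 3
Reactants: 4 tetrabenzylmyricetin; 5 iodomethane
Product: 6 3-methyl ether (7,3',4',5'-tetrabenzyloxy-5-hydroxy-3-methoxyflavone)
Conditions: MeI (1.2 equiv), K2CO3 (1.5 equiv), DMF, rt
Reagents that add atoms: iodomethane 5, CI
Why: Williamson O-methylation under mild carbonate conditions should take the more acidic, weakly chelated enolic 3-hydroxyl and leave the strongly chelated 5-hydroxyl untouched.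

Step 4
Reactants: 6 3-methyl ether; 7 N-iodosuccinimide
Product: 9 diiodophenol (7,3',4',5'-tetrabenzyloxy-5-hydroxy-6,8-diiodo-3-methoxyflavone), via 6-iodo monoiodide 8 (not isolated)
Conditions: NIS (2.3 equiv), TFA (0.3 equiv), CH2Cl2/MeCN 1:1, 0 °C to rt, dark; aq. Na2S2O3 work-up
Reagents that add atoms: N-iodosuccinimide 7, O=C1CCC(=O)N1I
Why: Electrophilic aromatic iodination: C6 (ortho to the free phenol, expected first) and then C8 are each activated by three oxygen donors (5-OH, 7-OBn, O1), whereas C2' and C6' of ring B have only two donors, adjoin the electron-poor pyranone and are hindered, so iodine should enter ring A only.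

Step 5
Reactants: 9 diiodophenol; 2 benzyl bromide
Product: 10 pentabenzyl diiodide (5,7,3',4',5'-pentabenzyloxy-6,8-diiodo-3-methoxyflavone)
Conditions: BnBr (2 equiv), K2CO3 (3 equiv), DMF, 70 °C
Reagents that add atoms: benzyl bromide 2, BrCc1ccccc1
Why: Williamson ether synthesis at raised temperature: the ortho iodine increases the acidity of the chelated phenol and benzyl bromide is a slim, reactive electrophile, so the last acidic proton should be removed before the palladium step.

Step 6
Reactants: 10 pentabenzyl diiodide; 11 trimethylboroxine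
Product: 13 pentabenzyl dimethylflavone (5,7,3',4',5'-pentabenzyloxy-3-methoxy-6,8-dimethylflavone), via 6-iodo-8-methyl monocoupled flavone 12 (not isolated)
Conditions: trimethylboroxine (2.5 equiv), Pd(OAc)2 (10 mol%), SPhos (2-dicyclohexylphosphino-2',6'-dimethoxybiphenyl, 20 mol%), K3PO4 (6 equiv), toluene/H2O 10:1, 100 °C, Ar
Reagents that add atoms: trimethylboroxine 11, CB1OB(C)OB(C)O1
Why: Pd(OAc)2 is reduced in the flask to a zerovalent palladium–SPhos complex that should insert first into the less flanked C8–I bond and, after release of 12, into the C6–I bond; at each site the methylboron species freed from the boroxine by aqueous phosphate hands its methyl group to divalent palladium and reductive elimination forms the aryl–CH3 bond. The closest known reaction type is the Suzuki–Miyaura methylation of doubly ortho-substituted aryl iodides with trimethylboroxine, as applied to iodinated 5,7-dioxygenated flavones. No ring is closed and no stereocentre is formed; the step adds only the two skeletal C–C bonds at C6 and C8. Site selectivity is not at issue, because the iodine atoms placed in step 4 define both positions. What the step needs is complete twofold coupling ahead of protodeiodination, which is secured by the bulky electron-rich biaryl phosphine (fast oxidative addition and reductive elimination at crowded carbons), by a methyl group that cannot undergo β-hydride elimination, by an excess of boroxine and by the absence of any free phenol. The benzyl ethers, the 3-methoxy group and the pyranone carbonyl are inert to these conditions.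

Step 7
Reactants: 13 pentabenzyl dimethylflavone
Product: 14 6,8-di-C-methylmyricetin 3-methyl ether (5,7,3',4',5'-pentahydroxy-3-methoxy-6,8-dimethylflavone)
Conditions: H2 (1 atm), 10% Pd/C, THF/MeOH 1:1, rt; filtration and concentration under Ar
Reagents that add atoms: none
Why: Catalytic hydrogenolysis should cleave the five benzylic C–O bonds, while the tetrasubstituted C2=C3 bond of the 3-methoxyflavone and the aryl methyl groups are not reduced at ambient pressure and temperature.

**Compound list**
1 | myricitrin (myricetin 3-O-α-L-rhamnopyranoside) | C[C@H]1[C@@H]([C@H]([C@H]([C@@H](O1)Oc1c(-c2cc(O)c(O)c(O)c2)oc2cc(O)cc(O)c2c1=O)O)O)O | starting material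
2 | benzyl bromide | BrCc1ccccc1 | starting material
3 | 7,3',4',5'-tetra-O-benzylmyricetin 3-O-α-L-rhamnopyranoside | C[C@H]1[C@@H]([C@H]([C@H]([C@@H](O1)Oc1c(-c2cc(OCc3ccccc3)c(OCc3ccccc3)c(OCc3ccccc3)c2)oc2cc(OCc3ccccc3)cc(O)c2c1=O)O)O)O | intermediate
4 | 7,3',4',5'-tetrabenzyloxy-3,5-dihydroxyflavone | Oc1c(-c2cc(OCc3ccccc3)c(OCc3ccccc3)c(OCc3ccccc3)c2)oc2cc(OCc3ccccc3)cc(O)c2c1=O | intermediate
5 | iodomethane | CI | starting material
6 | 7,3',4',5'-tetrabenzyloxy-5-hydroxy-3-methoxyflavone | COc1c(-c2cc(OCc3ccccc3)c(OCc3ccccc3)c(OCc3ccccc3)c2)oc2cc(OCc3ccccc3)cc(O)c2c1=O | intermediate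
7 | N-iodosuccinimide | O=C1CCC(=O)N1I | starting material
8 | 7,3',4',5'-tetrabenzyloxy-5-hydroxy-6-iodo-3-methoxyflavone (not isolated) | COc1c(-c2cc(OCc3ccccc3)c(OCc3ccccc3)c(OCc3ccccc3)c2)oc2cc(OCc3ccccc3)c(I)c(O)c2c1=O | intermediate
9 | 7,3',4',5'-tetrabenzyloxy-5-hydroxy-6,8-diiodo-3-methoxyflavone | COc1c(-c2cc(OCc3ccccc3)c(OCc3ccccc3)c(OCc3ccccc3)c2)oc2c(I)c(OCc3ccccc3)c(I)c(O)c2c1=O | intermediate
10 | 5,7,3',4',5'-pentabenzyloxy-6,8-diiodo-3-methoxyflavone | COc1c(-c2cc(OCc3ccccc3)c(OCc3ccccc3)c(OCc3ccccc3)c2)oc2c(I)c(OCc3ccccc3)c(I)c(OCc3ccccc3)c2c1=O | intermediate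
11 | trimethylboroxine | CB1OB(C)OB(C)O1 | starting material
12 | 5,7,3',4',5'-pentabenzyloxy-6-iodo-3-methoxy-8-methylflavone (not isolated) | COc1c(-c2cc(OCc3ccccc3)c(OCc3ccccc3)c(OCc3ccccc3)c2)oc2c(C)c(OCc3ccccc3)c(I)c(OCc3ccccc3)c2c1=O | intermediate
13 | 5,7,3',4',5'-pentabenzyloxy-3-methoxy-6,8-dimethylflavone | COc1c(-c2cc(OCc3ccccc3)c(OCc3ccccc3)c(OCc3ccccc3)c2)oc2c(C)c(OCc3ccccc3)c(C)c(OCc3ccccc3)c2c1=O | intermediate
14 | 6,8-di-C-methylmyricetin 3-methyl ether | COc1c(-c2cc(O)c(O)c(O)c2)oc2c(C)c(O)c(C)c(O)c2c1=O | target

**Count and risks**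
Total step count: 7. Longest linear sequence: 7 steps (1 → 3 → 4 → 6 → 9 → 10 → 13 → 14).

Steps most likely to fail:

1. Step 6. The second coupling at C6, which is flanked by two benzyloxy groups, may lag behind the first, so that hydrodeiodination overtakes methyl transfer and the coupling ends incomplete. The fallback sets out from 10 and changes the methyl donor from boron to zinc. A twofold Negishi coupling with MeZnCl (5 equiv, THF solution) and Pd(P(t-Bu)3)2 (5 mol%) in THF/NMP at rt to 50 °C needs neither base nor water, which removes the proton source and speeds transmetalation. It comes back to the route at 13; no new compound arises (F0).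

2. Step 4. The second iodination may stall, or iodine may be lost again because iodination of very electron-rich arenes is reversible under acid, leaving mono-iodinated material. The fallback sets out from 6 and changes the halogen. Irreversible dibromination with N-bromosuccinimide (2.1 equiv, DMF, 0 °C, dark) should give 7,3',4',5'-tetrabenzyloxy-6,8-dibromo-5-hydroxy-3-methoxyflavone F1. Benzylation as in step 5 (BnBr, K2CO3, DMF, 70 °C) should give 5,7,3',4',5'-pentabenzyloxy-6,8-dibromo-3-methoxyflavone F2. The twofold methylation of F2 with trimethylboroxine under Pd(OAc)2/SPhos/K3PO4 in toluene/H2O at 100 °C, a system that also activates aryl bromides, then comes back to the route at 13.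

3. Step 5. O-Alkylation of the chelated phenol may be slowed by the flanking iodine and the peri carbonyl, and long heating in base may then erode the C–I bonds. The fallback sets out from 6 and reverses the order of etherification and iodination. The unhindered phenol of 6 is benzylated first (BnBr, K2CO3, DMF, 70 °C) to 5,7,3',4',5'-pentabenzyloxy-3-methoxyflavone F3. This is then diiodinated with NIS (2.4 equiv) and catalytic TFA in MeCN at rt, C8 and C6 again being the carbons served by three oxygen donors. The sequence comes back to the route at 10.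

**Further compounds**
F0 | step 6 | none | none
F1 | step 4 | 7,3',4',5'-tetrabenzyloxy-6,8-dibromo-5-hydroxy-3-methoxyflavone | COc1c(-c2cc(OCc3ccccc3)c(OCc3ccccc3)c(OCc3ccccc3)c2)oc2c(Br)c(OCc3ccccc3)c(Br)c(O)c2c1=O
F2 | step 4 | 5,7,3',4',5'-pentabenzyloxy-6,8-dibromo-3-methoxyflavone | COc1c(-c2cc(OCc3ccccc3)c(OCc3ccccc3)c(OCc3ccccc3)c2)oc2c(Br)c(OCc3ccccc3)c(Br)c(OCc3ccccc3)c2c1=O
F3 | step 5 | 5,7,3',4',5'-pentabenzyloxy-3-methoxyflavone | COc1c(-c2cc(OCc3ccccc3)c(OCc3ccccc3)c(OCc3ccccc3)c2)oc2cc(OCc3ccccc3)cc(OCc3ccccc3)c2c1=O
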